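**Retrosynthetic overview**
1. Target 23 ⇐ photochemical E→Z isomerisation of the (E)-coumarate 22 ⇐ Mitsunobu coupling (inversion) of the macrocyclic (1R)-alcohol 20 with p-coumaric acid.
2. Key disconnection: ring bond C4–C5 of 20, closed by nickel-electrocatalytic decarboxylative alkenylation of seco acid 18 (primary redox-active ester + (E)-alkenyl iodide). This forms the only carbocycle, the 11-membered ring, after both ring alkenes are in place.
3. 18 ⇐ Johnson–Claisen rearrangement (sets C7=C8, E) of an isopropenyl carbinol made from δ-lactone 12; the (E)-iodoalkene (C3=C4) ⇐ Negishi carboalumination–iodination of homopropargylic alcohol 6.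
4. 6 ⇐ (R)-epichlorohydrin opened at both CH2 termini: prenyl Grignard through its γ-carbon (builds the quaternary CMe2), then acetylide. The carbinol carbon is carried unchanged until the final inversion.

Assumption: an operation run in one flask without isolating the intermediate is counted as one step.

**Route**

Step 1
Reactants: 1 (R)-epichlorohydrin; 2 prenylmagnesium chloride
Product: 3 (R)-1-chloro-4,4-dimethylhex-5-en-2-ol
Conditions: THF, −40 → 0 °C, no copper salt; aq. NH4Cl
Reagents that add atoms: none
Why: Allylic Grignard reagents open terminal epoxides at the CH2 carbon through their γ-carbon (SE2′ epoxide opening), so the prenyl reagent delivers the gem-dimethyl quaternary carbon bearing a vinyl group, while the carbinol carbon of 1 is not touched and keeps its configuration.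

Step 2
Reactants: 3 (R)-1-chloro-4,4-dimethylhex-5-en-2-ol; 4 lithium acetylide–ethylenediamine complex
Product: 6 (S)-6,6-dimethyloct-7-en-1-yn-4-ol, via epoxide 5 (not isolated)
Conditions: LiC≡CH·H2NCH2CH2NH2 (3 equiv), DMSO, 0 °C → rt; H2O
Reagents that add atoms: none
Why: The base closes the chloro alkoxide to the terminal epoxide (intramolecular Williamson reaction) and the acetylide opens it at CH2 (SN2), so no bond to the stereocentre is broken; the descriptor changes from R to S only because the CIP priorities change.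

Step 3
Reactants: 6 (S)-6,6-dimethyloct-7-en-1-yn-4-ol
Product: 8 (1E,4R)-1-iodo-2,6,6-trimethylocta-1,7-dien-4-ol, via alkenylalane 7 (not isolated)
Conditions: Me3Al (3 equiv), Cp2ZrCl2 (0.3 equiv), CH2Cl2, 0 °C → rt; then I2, THF, −30 → 0 °C
Reagents that add atoms: trimethylaluminium, C[Al](C)C; iodine, [I][I]
Why: Negishi zirconium-catalysed carboalumination adds Me–Al syn across the terminal alkyne with methyl on the internal carbon, and iodinolysis of the C–Al bond with retention gives the (E)-iodoalkene; the hindered vinyl group does not react.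

Step 4
Reactants: 8 (1E,4R)-1-iodo-2,6,6-trimethylocta-1,7-dien-4-ol
Product: 10 (5R,7E)-8-iodo-3,3,7-trimethyloct-7-ene-1,5-diol, via alkylborane 9 (not isolated)
Conditions: 9-BBN (2.5 equiv), THF, rt → 50 °C; then NaOH, H2O2, H2O, 0 °C → rt
Reagents that add atoms: hydrogen peroxide, OO
Why: Hydroboration–oxidation: 9-BBN adds anti-Markovnikov only to the monosubstituted alkene (the trisubstituted iodoalkene is inert) and alkaline peroxide converts C–B into C–OH.

Step 5
Reactants: 10 (5R,7E)-8-iodo-3,3,7-trimethyloct-7-ene-1,5-diol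
Product: 12 (6R)-6-[(2E)-3-iodo-2-methylprop-2-en-1-yl]-4,4-dimethyloxan-2-one, via lactol 11 (not isolated)
Conditions: TEMPO (0.2 equiv), PhI(OAc)2 (2.5 equiv), CH2Cl2, rt
Reagents that add atoms: none
Why: Oxoammonium (TEMPO) oxidation is selective for the primary alcohol; the aldehyde closes onto the C5 hydroxyl (helped by the gem-dimethyl group) to the free lactol, which is oxidised on to the δ-lactone (oxidative lactonisation), and this also masks the secondary alcohol.

Step 6
Reactants: 12 (6R)-6-[(2E)-3-iodo-2-methylprop-2-en-1-yl]-4,4-dimethyloxan-2-one; 13 isopropenylmagnesium bromide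
Product: 15 (7R,9E)-10-iodo-2,5,5,9-tetramethyldeca-1,9-diene-3,7-diol (C3 epimer mixture), via aluminium lactolate 14 (not isolated)
Conditions: i-Bu2AlH (1.1 equiv), CH2Cl2, −78 °C; then CH2=C(Me)MgBr (4 equiv), THF, −78 °C → rt; aq. potassium sodium tartrate
Reagents that add atoms: none
Why: Hydride addition to the lactone carbonyl stops at the tetrahedral diisobutylaluminium lactolate, which is stable at −78 °C; on warming with excess Grignard reagent it opens to the alkoxy aldehyde, to which the alkenyl Grignard adds (1,2-addition). The new carbinol centre forms as a mixture, which does not matter because it is destroyed in step 7.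

Step 7
Reactants: 15 (7R,9E)-10-iodo-2,5,5,9-tetramethyldeca-1,9-diene-3,7-diol; 16 triethyl orthoacetate
Product: 18 (4E,9R,11E)-9-hydroxy-12-iodo-4,7,7,11-tetramethyldodeca-4,11-dienoic acid, via ethyl ester 17 (not isolated)
Conditions: MeC(OEt)3 (10 equiv), EtCO2H (0.1 equiv), 140 °C, EtOH distilled off; evaporate; 1 M HCl, THF, rt, 10 min; then KOH, EtOH–H2O, 50 °C; 1 M HCl to pH 3
Reagents that add atoms: potassium hydroxide, [K+].[OH-]
Why: Johnson–Claisen orthoester rearrangement through a chair transition state with the bulky chain equatorial gives the (E)-trisubstituted alkene from both C3 epimers and adds the two-carbon ester. The brief acid treatment hydrolyses any mixed orthoester on the C9 hydroxyl, and KOH then cleaves the ethyl ester together with any C9 acetate.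

Step 8
Reactants: 18 (4E,9R,11E)-9-hydroxy-12-iodo-4,7,7,11-tetramethyldodeca-4,11-dienoic acid
Product: 20 (1R,3E,7E)-3,7,10,10-tetramethylcycloundeca-3,7-dien-1-ol, via phthalimide ester 19 (not isolated)
Conditions: N-hydroxyphthalimide (1.1 equiv), DIC (1.1 equiv), DMF, rt, no DMAP; then syringe-pump addition (12 h) into NiCl2·6H2O (0.2 equiv), 2,2′-bipyridine (0.2 equiv), AgNO3 (0.3 equiv), DMF, Mg anode / reticulated vitreous carbon cathode, constant current 4 mA, rt, 2 mM final concentration
Reagents that add atoms: none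
Why: Proposed new method: cathodically generated low-valent nickel–bipyridine inserts into the C(sp2)–I bond to give a divalent alkenylnickel, one-electron reduction of the tethered N-acyloxyphthalimide (by monovalent nickel or at the silver-coated cathode) releases CO2 and a primary radical at the carbon that was α to the carboxyl, this radical is captured by the alkenylnickel in the same molecule, and reductive elimination from trivalent nickel closes the 11-membered ring with retention of the (E)-alkene geometry, slow addition keeping the seco compound dilute enough for ring closure to outrun dimerisation; the closest known reaction type is the intermolecular nickel-electrocatalytic decarboxylative alkenylation of primary redox-active esters with trisubstituted alkenyl iodides used for acyclic polyene terpenes, which has not been used to close a medium carbocycle.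

Step 9
Reactants: 20 (1R,3E,7E)-3,7,10,10-tetramethylcycloundeca-3,7-dien-1-ol; 21 (E)-p-coumaric acid
Product: 22 (1S,3E,7E)-3,7,10,10-tetramethylcycloundeca-3,7-dien-1-yl (2E)-3-(4-hydroxyphenyl)prop-2-enoate
Conditions: PPh3 (1.5 equiv), DIAD (1.5 equiv), THF, 0 °C → rt
Reagents that add atoms: none
Why: Mitsunobu esterification: the carboxylic acid, far more acidic than the phenol, displaces the oxyphosphonium group by SN2, which inverts C1 from R to S, the configuration of the target.

Step 10
Reactants: 22 (1S,3E,7E)-3,7,10,10-tetramethylcycloundeca-3,7-dien-1-yl (2E)-3-(4-hydroxyphenyl)prop-2-enoate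
Product: 23 (1S,3E,7E)-3,7,10,10-tetramethylcycloundeca-3,7-dien-1-yl (2Z)-3-(4-hydroxyphenyl)prop-2-enoate
Conditions: fac-Ir(ppy)3 [tris(2-phenylpyridinato)iridium] (1 mol %), MeCN, 450 nm LEDs, Ar, rt; chromatography, recovered 22 recycled
Reagents that add atoms: none
Why: Triplet energy transfer from the excited sensitiser isomerises the conjugated (E)-enoate to the less conjugated (Z)-isomer, which accumulates at the photostationary state (contra-thermodynamic E→Z photoisomerisation); the isolated ring alkenes and the stereocentre are not excited and stay as they are.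

**Compound list**
1 | (R)-epichlorohydrin, (2R)-2-(chloromethyl)oxirane | ClC[C@H]1CO1 | starting material
2 | prenylmagnesium chloride (3-methylbut-2-en-1-ylmagnesium chloride) | CC(C)=CC[Mg]Cl | starting material
3 | (R)-1-chloro-4,4-dimethylhex-5-en-2-ol | C=CC(C)(C)C[C@@H](O)CCl | intermediate
4 | lithium acetylide–ethylenediamine complex | [Li+].[C-]#C.NCCN | starting material
5 | (R)-2-(2,2-dimethylbut-3-en-1-yl)oxirane (not isolated) | C=CC(C)(C)C[C@@H]1CO1 | intermediate
6 | (S)-6,6-dimethyloct-7-en-1-yn-4-ol | C=CC(C)(C)C[C@@H](O)CC#C | intermediate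
7 | [(1E,4R)-4-(dimethylalumanyloxy)-2,6,6-trimethylocta-1,7-dien-1-yl]dimethylalumane (not isolated) | C=CC(C)(C)C[C@@H](O[Al](C)C)C/C(C)=C/[Al](C)C | intermediate
8 | (1E,4R)-1-iodo-2,6,6-trimethylocta-1,7-dien-4-ol | C=CC(C)(C)C[C@@H](O)C/C(C)=C/I | intermediate
9 | 9-[(5R,7E)-5-(9-borabicyclo[3.3.1]nonan-9-yloxy)-8-iodo-3,3,7-trimethyloct-7-en-1-yl]-9-borabicyclo[3.3.1]nonane (not isolated) | B1(C2CCCC1CCC2)CCC(C)(C)C[C@@H](OB1C2CCCC1CCC2)C/C(C)=C/I | intermediate
10 | (5R,7E)-8-iodo-3,3,7-trimethyloct-7-ene-1,5-diol | OCCC(C)(C)C[C@@H](O)C/C(C)=C/I | intermediate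
11 | (6R)-6-[(2E)-3-iodo-2-methylprop-2-en-1-yl]-4,4-dimethyloxan-2-ol, anomer mixture (not isolated) | OC1CC(C)(C)C[C@@H](O1)C/C(C)=C/I | intermediate
12 | (6R)-6-[(2E)-3-iodo-2-methylprop-2-en-1-yl]-4,4-dimethyloxan-2-one | O=C1CC(C)(C)C[C@@H](O1)C/C(C)=C/I | intermediate
13 | isopropenylmagnesium bromide (prop-1-en-2-ylmagnesium bromide) | CC(=C)[Mg]Br | starting material
14 | {[(6R)-6-[(2E)-3-iodo-2-methylprop-2-en-1-yl]-4,4-dimethyloxan-2-yl]oxy}bis(2-methylpropyl)alumane, anomer mixture (not isolated) | CC(C)C[Al](CC(C)C)OC1CC(C)(C)C[C@@H](O1)C/C(C)=C/I | intermediate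
15 | (7R,9E)-10-iodo-2,5,5,9-tetramethyldeca-1,9-diene-3,7-diol, C3 epimer mixture | C=C(C)C(O)CC(C)(C)C[C@@H](O)C/C(C)=C/I | intermediate
16 | triethyl orthoacetate (1,1,1-triethoxyethane) | CCOC(C)(OCC)OCC | starting material
17 | ethyl (4E,9R,11E)-9-hydroxy-12-iodo-4,7,7,11-tetramethyldodeca-4,11-dienoate (not isolated) | CCOC(=O)CC/C(C)=C/CC(C)(C)C[C@@H](O)C/C(C)=C/I | intermediate
18 | (4E,9R,11E)-9-hydroxy-12-iodo-4,7,7,11-tetramethyldodeca-4,11-dienoic acid | OC(=O)CC/C(C)=C/CC(C)(C)C[C@@H](O)C/C(C)=C/I | intermediate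
19 | 1,3-dioxoisoindolin-2-yl (4E,9R,11E)-9-hydroxy-12-iodo-4,7,7,11-tetramethyldodeca-4,11-dienoate (not isolated) | O=C(CC/C(C)=C/CC(C)(C)C[C@@H](O)C/C(C)=C/I)ON1C(=O)c2ccccc2C1=O | intermediate
20 | (1R,3E,7E)-3,7,10,10-tetramethylcycloundeca-3,7-dien-1-ol | C/C1=C\CC(C)(C)C[C@@H](O)C/C(C)=C/CC1 | intermediate
21 | (E)-p-coumaric acid, (2E)-3-(4-hydroxyphenyl)prop-2-enoic acid | OC(=O)/C=C/c1ccc(O)cc1 | starting material
22 | (1S,3E,7E)-3,7,10,10-tetramethylcycloundeca-3,7-dien-1-yl (2E)-3-(4-hydroxyphenyl)prop-2-enoate | C/C1=C\CC(C)(C)C[C@H](OC(=O)/C=C/c2ccc(O)cc2)C/C(C)=C/CC1 | intermediate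
23 | (1S,3E,7E)-3,7,10,10-tetramethylcycloundeca-3,7-dien-1-yl (2Z)-3-(4-hydroxyphenyl)prop-2-enoate (CNP0152312.2) | C/C1=C\CC(C)(C)C[C@H](OC(=O)/C=C\c2ccc(O)cc2)C/C(C)=C/CC1 | target

**Step count**
Total steps: 10. Longest linear sequence: 10 (fully linear; all partners are bought).

**Three steps most likely to fail, with fallbacks**

1. Step 8 (new electrochemical ring closure). Risks are dimer formation, simple reduction of the radical, and partial loss of the C7=C8 geometry through reversible 3-exo closure of the homoallylic radical. The fallback closes the same C4–C5 bond by a B-alkyl Suzuki–Miyaura macrocyclisation, which is known chemistry. It sets out from lactone 12. Reduction with i-Bu2AlH (CH2Cl2, −78 °C) and aqueous potassium sodium tartrate work-up gives the free lactol 11, isolated here. Wittig reaction with Ph3P=C(Me)CHO (toluene, 90 °C) gives (2E,7R,9E)-7-hydroxy-10-iodo-2,5,5,9-tetramethyldeca-2,9-dienal F1. Methylenation with Ph3P=CH2 (THF, 0 °C) gives (1E,4R,8E)-1-iodo-2,6,6,9-tetramethylundeca-1,8,10-trien-4-ol F2. 9-BBN (2.5 equiv, THF) adds to the terminal CH2=CH of the diene to give the homoallylic alkylborane, carried with its O-borinate, 9-[(3E,8R,10E)-8-(9-borabicyclo[3.3.1]nonan-9-yloxy)-11-iodo-3,6,6,10-tetramethylundeca-3,10-dien-1-yl]-9-borabicyclo[3.3.1]nonane F3 (not isolated). Slow addition of F3 to PdCl2(dppf), AsPh3 and Cs2CO3 in DMF–THF–H2O at 50 °C couples C–B with C–I and gives 20, where the route continues with step 9.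

2. Step 1 (regiochemistry of the prenyl Grignard: γ against α attack, and chloride opening of the epoxide by the magnesium salt). The fallback builds the quaternary carbon by alkylation of a tertiary nitrile anion and sets out from 1. Lithiated isobutyronitrile (LDA, THF, −78 → 0 °C) opens the epoxide at CH2 and the chloro alkoxide closes again, giving (R)-2,2-dimethyl-3-(oxiran-2-yl)propanenitrile F4. i-Bu2AlH (toluene, −78 °C; buffered aqueous work-up) gives (R)-2,2-dimethyl-3-(oxiran-2-yl)propanal F5. Ph3P=CH2 (THF, 0 °C) gives epoxide 5, which is isolated here and opened with 4 as in step 2, so the route is rejoined at 5.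

3. Step 9 (Mitsunobu reaction of a ring secondary alcohol with an unprotected hydroxycinnamic acid: phenol O-alkylation, addition of the betaine to the enoate, elimination). The fallback separates inversion from acylation and builds the cinnamate C=C afterwards; it sets out from 20. Mitsunobu reaction with 4-nitrobenzoic acid (PPh3, DIAD, THF) gives (1S,3E,7E)-3,7,10,10-tetramethylcycloundeca-3,7-dien-1-yl 4-nitrobenzoate F6. K2CO3 in MeOH gives (1S,3E,7E)-3,7,10,10-tetramethylcycloundeca-3,7-dien-1-ol F7. Meldrum's acid (toluene, 100 °C) acylates with retention to 3-oxo-3-{[(1S,3E,7E)-3,7,10,10-tetramethylcycloundeca-3,7-dien-1-yl]oxy}propanoic acid F8. Knoevenagel–Doebner condensation with 4-hydroxybenzaldehyde (pyridine, cat. piperidine, 80 °C, loss of CO2) gives the (E)-coumarate 22, where the route continues with step 10.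

**Further compounds**
F1 | step 8 | (2E,7R,9E)-7-hydroxy-10-iodo-2,5,5,9-tetramethyldeca-2,9-dienal | O=C/C(C)=C/CC(C)(C)C[C@@H](O)C/C(C)=C/I
F2 | step 8 | (1E,4R,8E)-1-iodo-2,6,6,9-tetramethylundeca-1,8,10-trien-4-ol | C=C/C(C)=C/CC(C)(C)C[C@@H](O)C/C(C)=C/I
F3 | step 8 | 9-[(3E,8R,10E)-8-(9-borabicyclo[3.3.1]nonan-9-yloxy)-11-iodo-3,6,6,10-tetramethylundeca-3,10-dien-1-yl]-9-borabicyclo[3.3.1]nonane | B1(C2CCCC1CCC2)CC/C(C)=C/CC(C)(C)C[C@@H](OB1C2CCCC1CCC2)C/C(C)=C/I
F4 | step 1 | (R)-2,2-dimethyl-3-(oxiran-2-yl)propanenitrile | N#CC(C)(C)C[C@@H]1CO1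
F5 | step 1 | (R)-2,2-dimethyl-3-(oxiran-2-yl)propanal | O=CC(C)(C)C[C@@H]1CO1
F6 | step 9 | (1S,3E,7E)-3,7,10,10-tetramethylcycloundeca-3,7-dien-1-yl 4-nitrobenzoate | C/C1=C\CC(C)(C)C[C@H](OC(=O)c2ccc(cc2)[N+](=O)[O-])C/C(C)=C/CC1
F7 | step 9 | (1S,3E,7E)-3,7,10,10-tetramethylcycloundeca-3,7-dien-1-ol | C/C1=C\CC(C)(C)C[C@H](O)C/C(C)=C/CC1
F8 | step 9 | 3-oxo-3-{[(1S,3E,7E)-3,7,10,10-tetramethylcycloundeca-3,7-dien-1-yl]oxy}propanoic acid | C/C1=C\CC(C)(C)C[C@H](OC(=O)CC(O)=O)C/C(C)=C/CC1
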